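**Retrosynthetic overview**
- The prenyl terminus (C14=C15) comes from a vinyl group by cross-metathesis. C12–C13 comes from an enal plus a chiral allylborane, which sets 12R. These are the only C–C bond formations.
- Key disconnection: C1–OAc and C20–OH are cut together, back to the 2-alkyl-1,3-diene of (6R,7R)-epoxy-β-sinensal plus peracetic acid. This is a new palladium-catalysed 1,4-acetoxy-hydroxylation that sets the 2E olefin and differentiates the two allylic oxygens without protecting groups.
- C6–O and C7–O come from Shi epoxidation of β-sinensal. The oxirane is the only ring and is closed in step 2.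
- C12=O comes from SeO2 allylic oxidation of the bulk sesquiterpene (E)-β-farnesene, which already holds C1–C12, C20, both methyl branches and the 6E olefin.

Assumption: atom numbers follow the geranylgeraniol skeleton of the target (C1 = CH2OAc, C20 = CH2OH on C3), and the SMILES is read as 2E,6R,7R,10E,12R.

**Step 1**
Reactants: 1 (E)-β-farnesene
Product: 3 β-sinensal (2E,6E)-2,6-dimethyl-10-methylidenedodeca-2,6,11-trienal, via allylic alcohol 2 (not isolated)
Conditions: SeO2 (0.1 equiv), salicylic acid (0.1 equiv), t-BuOOH (2 equiv), CH2Cl2, 0 °C to rt; filter, then MnO2 (10 equiv), CH2Cl2, rt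
Reagents that add atoms: tert-butyl hydroperoxide CC(C)(C)OO (oxygen atom, relayed through catalytic SeO2 O=[Se]=O)
Why: SeO2 allylic oxidation (ene reaction, then [2,3]-sigmatropic shift) attacks the most electron-rich and least hindered trisubstituted olefin at its (E)-methyl group, which fixes the 10E geometry; MnO2 then oxidises only the allylic alcohol, this conversion of β-farnesene into β-sinensal is known, and no stereocentre is formed.

**Step 2**
Reactants: 3 β-sinensal
Product: 4 (6R,7R)-epoxy-β-sinensal (2E)-2-methyl-5-[(2R,3R)-2-methyl-3-(3-methylidenepent-4-en-1-yl)oxiran-2-yl]pent-2-enal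
Conditions: D-fructose-derived Shi ketone (0.3 equiv), Oxone (2KHSO5·KHSO4·K2SO4, 1.0 equiv), K2CO3 (4.2 equiv), n-Bu4NHSO4 (cat.), MeCN–CH2(OMe)2 / aq Na2B4O7–Na2EDTA buffer (pH 10.5), −5 to 0 °C, 2 h
Reagents that add atoms: potassium peroxymonosulfate (active part of Oxone) [K+].[O-]S(=O)(=O)OO
Why: In this Shi asymmetric epoxidation the electrophilic chiral dioxirane takes the only isolated trisubstituted olefin (C6=C7) and leaves the electron-poor enal olefin and the less substituted conjugated diene; the spiro transition state of the D-fructose ketone gives (R,R)-epoxides from (E)-trisubstituted olefins, so C6 and C7 are set together (about 90–95% ee expected) with C5 and C8 trans by stereospecific syn addition.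

**Step 3**
Reactants: 4 (6R,7R)-epoxy-β-sinensal; 5 peracetic acid
Product: 7 (2E)-3-(hydroxymethyl)-5-[(2R,3R)-3-methyl-3-[(3E)-4-methyl-5-oxopent-3-en-1-yl]oxiran-2-yl]pent-2-en-1-yl acetate, via allylpalladium acetate 6 (not isolated)
Conditions: Pd(OAc)2 (5 mol %), n-Bu4NOAc (0.5 equiv), AcOH (5 equiv), AcOOH (1.2 equiv, NaOAc-buffered, syringe pump over 6 h), EtOAc, 0 to 15 °C
Reagents that add atoms: peracetic acid CC(=O)OO
Why: Proposed new method: a palladium-catalysed 1,4-acetoxy-hydroxylation of a 2-alkyl-1,3-diene with peracetic acid as the only stoichiometric reagent, in which acetate attacks the diene bound to divalent palladium at the unsubstituted vinyl terminus C1 (the regiochemistry of the known Bäckvall 1,4-acetoxychlorination of isoprene) to give the syn 1-(acetoxymethyl)-2-alkyl-allylpalladium acetate 6; without benzoquinone or another π-acceptor 6 is inert to acetate, but the peracid oxygenates it at the unhindered CH2 terminus C20 (ligand exchange to Pd–OOAc, then a 1,2-shift of carbon from Pd to O as in organoborane oxidation, the stoichiometric peracid oxidation of isolated allylpalladium complexes to allylic alcohols being known), and protonolysis of the palladium alkoxide returns Pd(OAc)2 so that palladium stays divalent throughout; the syn geometry of 6 places C1 trans to C20 and sets the 2E olefin, slow addition keeps free peracid too low for background epoxidation, the acetate buffer protects the oxirane, and the closest known reaction types are the Bäckvall 1,4-oxidation of dienes and the peracid oxidation of allylpalladium complexes.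

**Step 4**
Reactants: 7 epoxy hydroxy-acetate enal; 8 lIpc2B(allyl), the B-allyldiisopinocampheylborane of the (−)-α-pinene series
Product: 10 (2E)-3-(hydroxymethyl)-5-[(2R,3R)-3-[(3E,5R)-5-hydroxy-4-methylocta-3,7-dien-1-yl]-3-methyloxiran-2-yl]pent-2-en-1-yl acetate, via diisopinocampheylborinate 9 (not isolated)
Conditions: 8 (2.2 equiv, 1 M in pentane), Et2O, −78 °C, 2 h; then MeOH, pH 7 buffer (NaH2PO4/Na2HPO4), 30% H2O2, 0 °C
Reagents that add atoms: lIpc2B(allyl) C=CCB([C@H]1C[C@H]2C[C@@H]([C@@H]1C)C2(C)C)[C@H]1C[C@H]2C[C@@H]([C@@H]1C)C2(C)C
Why: Brown asymmetric allylboration runs through a closed chair transition state, and the (−)-α-pinene-derived reagent adds to the Re face of α-methyl enals to give the 12R alcohol under reagent control (C6 and C7 are too remote to interfere); at −78 °C the aldehyde reacts far faster than acetate or epoxide, the extra equivalent covers the free C20–OH, and the neutral peroxide work-up spares the acetate.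

**Step 5**
Reactants: 10 homoallylic alcohol; 11 2-methyl-2-butene
Product: 12 target (2E)-3-(hydroxymethyl)-5-[(2R,3R)-3-[(3E,5R)-5-hydroxy-4,8-dimethylnona-3,7-dien-1-yl]-3-methyloxiran-2-yl]pent-2-en-1-yl acetate
Conditions: second-generation Hoveyda–Grubbs catalyst (3 mol %), 2-methyl-2-butene/CH2Cl2 (1:1), 35 °C, sealed tube, 12 h
Reagents that add atoms: 2-methyl-2-butene CC=C(C)C
Why: Olefin cross-metathesis with 2-methyl-2-butene turns the monosubstituted vinyl group into the isopropylidene (prenyl) terminus with loss of propene, while the trisubstituted olefins, oxirane, acetate and free alcohols are inert to the ruthenium carbene and no stereocentre is touched.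

**Compound list**
1 | (E)-β-farnesene, (6E)-7,11-dimethyl-3-methylidenedodeca-1,6,10-triene | C=CC(=C)CC/C=C(\C)CCC=C(C)C | starting material
2 | (2E,6E)-2,6-dimethyl-10-methylidenedodeca-2,6,11-trien-1-ol | C=CC(=C)CC/C=C(\C)CC/C=C(\C)CO | intermediate (not isolated)
3 | β-sinensal | C=CC(=C)CC/C=C(\C)CC/C=C(\C)C=O | intermediate
4 | (6R,7R)-epoxy-β-sinensal | C=CC(=C)CC[C@H]1O[C@]1(C)CC/C=C(\C)C=O | intermediate
5 | peracetic acid | CC(=O)OO | starting material
6 | allylpalladium acetate (drawn as the C20-bound σ form of the syn π-allyl complex) | CC(=O)OC/C=C(/C[Pd]OC(C)=O)CC[C@H]1O[C@]1(C)CC/C=C(\C)C=O | intermediate (not isolated)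
7 | (2E,6R,7R,10E)-1-acetoxy-20-hydroxy-6,7-epoxy-12-al | CC(=O)OC/C=C(/CO)CC[C@H]1O[C@]1(C)CC/C=C(\C)C=O | intermediate
8 | lIpc2B(allyl), from (−)-α-pinene | C=CCB([C@H]1C[C@H]2C[C@@H]([C@@H]1C)C2(C)C)[C@H]1C[C@H]2C[C@@H]([C@@H]1C)C2(C)C | starting material
9 | C12-O-diisopinocampheylborinate of 10 | CC(=O)OC/C=C(/CO)CC[C@H]1O[C@]1(C)CC/C=C(\C)[C@H](OB([C@H]1C[C@H]2C[C@@H]([C@@H]1C)C2(C)C)[C@H]1C[C@H]2C[C@@H]([C@@H]1C)C2(C)C)CC=C | intermediate (not isolated)
10 | (12R)-homoallylic alcohol | CC(=O)OC/C=C(/CO)CC[C@H]1O[C@]1(C)CC/C=C(\C)[C@H](O)CC=C | intermediate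
11 | 2-methyl-2-butene | CC=C(C)C | starting material
12 | CNP0323680.1 | CC(=O)OC/C=C(/CO)CC[C@H]1O[C@]1(C)CC/C=C(\C)[C@H](O)CC=C(C)C | target

**Total step count:** 5. **Longest linear sequence:** 5.

**Steps most likely to fail**

Step 3, the new reaction, is the largest risk. Tetravalent palladium could form and give C–OAc instead of C–OH, leading to the 1,4-diacetate. Peracid could be decomposed on palladium, or the vinyl group could be oxidised in a Wacker-type reaction. The fallback uses known chemistry, sets out from 4 and returns at 7. m-CPBA (1.0 equiv) with NaHCO3 in CH2Cl2 at 0 °C epoxidises the more substituted diene double bond C3=C20, the only nucleophilic olefin left. This gives the vinyl bis-epoxide F1 as both C3 epimers, and that centre is erased in the next step. Pd(PPh3)4 (1 mol %) with AcOH (1.5 equiv) in THF at 0 °C then ionises only the vinyl epoxide with zerovalent palladium. Acetate adds at C1, as in the Tsuji–Trost 1,4-opening known for isoprene monoxide, to give 7. The 2E isomer is the major product and the 2Z isomer is removed by chromatography.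

Step 2 is the second risk. The enal may not tolerate basic peroxymonosulfate, being lost to carboxylic acid or to nucleophilic epoxidation. The fallback moves the epoxidation to the alcohol oxidation level, sets out from 2 and returns at 4. After the SeO2 stage the crude is treated with NaBH4 and alcohol 2 is isolated. Ac2O/pyridine gives the allylic acetate F2, whose C10=C11 olefin is deactivated in the same way as the 2,3-olefin of farnesyl acetate. The same Shi conditions give the (6R,7R)-epoxy acetate F3. K2CO3 (0.2 equiv) in MeOH at 0 °C gives the epoxy alcohol F4, and MnO2 in CH2Cl2 gives 4.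

Step 4 is the third risk. The free C20–OH consumes borane, and the acetate could be lost during work-up. The fallback replaces the stoichiometric chiral borane by Brønsted-acid catalysis, sets out from 7 and returns at 10. Allylboronic acid pinacol ester (1.3 equiv) and (R)-TRIP phosphoric acid (5 mol %) in toluene at −30 °C give the pinacol borate ester F5. This hydrolyses on silica gel to 10 without any oxidant. The sense of induction is checked by Mosher analysis, and the antipodal acid is used if required.

**Further compounds**
F1 | step 3 | vinyl bis-epoxide, 3,20:6,7-diepoxide of β-sinensal (C3 epimers) | C=CC1(CC[C@H]2O[C@]2(C)CC/C=C(\C)C=O)CO1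
F2 | step 2 | (2E,6E)-2,6-dimethyl-10-methylidenedodeca-2,6,11-trien-1-yl acetate | C=CC(=C)CC/C=C(\C)CC/C=C(\C)COC(C)=O
F3 | step 2 | (6R,7R)-epoxy acetate | C=CC(=C)CC[C@H]1O[C@]1(C)CC/C=C(\C)COC(C)=O
F4 | step 2 | (6R,7R)-epoxy alcohol | C=CC(=C)CC[C@H]1O[C@]1(C)CC/C=C(\C)CO
F5 | step 4 | C12-O-pinacol borate ester of 10 | CC(=O)OC/C=C(/CO)CC[C@H]1O[C@]1(C)CC/C=C(\C)[C@H](OB1OC(C)(C)C(C)(C)O1)CC=C
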